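Read the time axis first. In the larch run, which is this flask followed so far, left-handed product reads 0% at 20.0 s and 5.9% at 90.0 s.

- larch: left-handed substrate 0.95 M; right-handed substrate 0.95 M; gas 200 mM (held); free catalyst 9.5 mM; racemization catalyst 140 mM; impurity 1.8 mM; added ligand 510 mM; the very flask that is asked about, followed so far
- flask: left-handed substrate 0.95 M; gas 200 mM (held); free catalyst 9.5 mM; racemization catalyst 140 mM; impurity 1.8 mM; added ligand 510 mM; right-handed substrate 0.95 M; time 3.0 min

larch run (percent of the left-handed substrate and right-handed substrate together charged)

| time / s | left-handed substrate / % | right-handed substrate / % | left-handed product / % |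
|---|---|---|---|
| 10.0 | 50.3 | 50.5 | 0 |
| 12.0 | 48.6 | 49.5 | 0.2 |
| 20.0 | 49.2 | 49.6 | 0 |
| 30.0 | 48.5 | 49.4 | 1.7 |
| 50.0 | 46.4 | 50.0 | 3.7 |
| 90.0 | 44.3 | 48.3 | 5.9 |

(scatter of a reading: 0.5 percentage points)

- part of the left-handed substrate and right-handed substrate charged together that has reacted at 3.0 min
- excess of left-handed product over right-handed product in the product at 3.0 min
- excess of right-handed substrate over left-handed substrate among what is left of the two at 3.0 min

- free catalyst is single-handed; left-handed substrate and right-handed substrate are mirror images of each other, charged as a racemate, each of them at the stated concentration
- at the start none of coupling partner is dissolved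
- what may be going on: racemization catalyst + added ligand <-> idle complex; coupling partner + free catalyst + right-handed substrate -> free catalyst + right-handed product; free catalyst + impurity -> spent catalyst; left-handed substrate + racemization catalyst <-> right-handed substrate + racemization catalyst; coupling partner + free catalyst + left-handed substrate -> free catalyst + left-handed product; gas <-> coupling partner
- an excess is the difference of the two amounts in percent of their sum
- an excess is below zero if the other one leads

At the start none of the coupling partner is dissolved. Impurity turns free catalyst into spent catalyst one for one. The impurity charge is smaller than the catalyst charge. Assume the impurity goes completely, and reckon what remains: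

f = 1 − c(impurity) / c(free catalyst) = 81.1%

Call f the working share: the part of the charged catalyst that the impurity leaves free. Both product steps run through free catalyst. At fixed coupling partner and substrate, their rates therefore scale with f.

Now replace the curve by its mean. Take the larch readings from 30.0 s to 90.0 s:

m = 1.33 mM s⁻¹

Extend this from the last reading to the asked time:

left-handed product at 3.0 min = 12.2%

Check the error. The later stretch alone, from 50.0 s, gives 10.8%. Commit to the mean line, with that gap as its margin.

The balance at 90.0 s leaves 1.50% for right-handed product. Three readings of 0.5 percentage points each stand inside that figure, so don't build a selectivity factor on it.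

The forecast gives 12.5%, 70% and 8.5%, and holds that “Racemization therefore looks slow”.

The flask gives 15.7%, 87.7% and 9.39%.

    racemization catalyst + added ligand ⇌ idle complex (K = 0.510 M⁻¹, k = 0.520 M⁻¹ s⁻¹)
    coupling partner + free catalyst + right-handed substrate → free catalyst + right-handed product (k = 0.130 M⁻² s⁻¹)
    free catalyst + impurity → spent catalyst (k = 2100 M⁻¹ s⁻¹)
    left-handed substrate + racemization catalyst ⇌ right-handed substrate + racemization catalyst, rate k4*[racemization catalyst]*[left-handed substrate] forward; the back reaction follows from the equilibrium constant (k = 0.0330 M⁻¹ s⁻¹)
    coupling partner + free catalyst + left-handed substrate → free catalyst + left-handed product (k = 2.20 M⁻² s⁻¹)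
    gas ⇌ coupling partner, rate k6*(csat - [coupling partner]) (kL = 0.0270 s⁻¹)

At 3.00 min this flask holds 81.1% of its catalyst free, the value of f, with impurity at 0%. At that time it makes coupling partner 1.04 times as fast as it uses it, against 1.17 at 1.16 min, and coupling partner stands at 0.133 M, below the saturation 200 mM. Take the neighbour flask with 0.0072 M impurity: f becomes 24.2%, and that flask holds 24.2% free. Scaling this flask's left-handed product by the two working shares gives 4.40%. The neighbour flask holds 6.04%, with coupling partner at 0.170 M.

The earlier runs and the new flask were computed with constants of no real substance; the scatter is artificial.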